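The earlier runs and the new flask stem from a simulated flask with made-up constants, noise included.

**The pitfall.** Taking the highest reading for the peak is the trap: birch and oak both show 90% at 2.50 d, but readings so far apart don't place a peak. Birch's monomer in chains rises and later reads 63% at 8.00 d, which is kinetic against thermodynamic control.

all flasks: free monomer 0.60 M
- birch: pre-initiator 0.65 mM; run made earlier
- oak: pre-initiator 0.98 mM; run made earlier
- flask: pre-initiator 1.3 mM; time 12 d

| run | time / d | monomer in chains / % | free monomer / % |
|---|---|---|---|
| birch | 0.417 | 18 | 82 |
| birch | 1.04 | 71 | 24 |
| birch | 2.50 | 90 | 1 |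
| birch | 8.00 | 63 | 0 |
| oak | 0.417 | 25 | 76 |
| oak | 1.04 | 81 | 17 |
| oak | 2.50 | 90 | 2 |
| oak | 8.00 | 67 | 0 |

(each reading ± 1.5 percentage points)

- reactions considered so far: free monomer + initiator -> living end + monomer in chains; pre-initiator -> initiator; monomer in chains <-> isomer of the product; free monomer + living end -> monomer in chains + living end

- the best time, 12 d at the latest, for monomer in chains
- the amount of monomer in chains, in percent of the free monomer charged, at that time
- the first time at which monomer in chains reaches 65%, in the same percent, in d

**First link.** Birch reads 1% free monomer at 2.50 d. Its monomer in chains then falls to 63% at 8.00 d, which in logarithms is a loss of 0.0648 d⁻¹.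

**Filling.** I take the logarithm of the free share as growing in size with time squared. I call filling time the time at which that logarithm reaches minus one. The readings at 1.04 d give a filling time of 0.871 d for birch and 0.781 d for oak. Birch's over oak's is 1.12, and the fourth root of the charge ratio is 1.11. So I scale by that root, and the flask gets 0.728 d.

**The peak.** I put the peak where feed equals loss. From a first guess of 1.46 d, one pass through the logarithm gives 1.53 d for the flask.

**Weak link.** That loss rests on one pair of readings with a scatter of 1.5 percentage points. Oak gives 0.0537 d⁻¹. Pooling both gives 0.0593 d⁻¹, the fade rate, the first-order loss of monomer in chains once free monomer reads 1% or 2%. My peak for the flask becomes 1.55 d. Chains then have a median age of 0.943 d, so I commit to 93.6%. I expect the flask to reach the level at 0.746 d.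

**The forecast.** It says 1.5 d, 94% and 0.72 d, reasoning that “The peak falls where monomer feed equals isomer loss”. My times are later: 0.746 d against 0.72 d, and 1.55 d against 1.5 d.

**The result.** The flask gives 1.53 d, 92.7% and 0.699 d.

    free monomer + initiator → living end + monomer in chains (k = 3.85 × 10⁻⁵ M⁻¹ s⁻¹)
    pre-initiator → initiator (k = 3.01 × 10⁻⁵ s⁻¹)
    monomer in chains ⇌ isomer of the product (K = 2.60, k = 7.68 × 10⁻⁷ s⁻¹)
    free monomer + living end → monomer in chains + living end, rate k4*[living end]*[free monomer] (k = 0.0797 M⁻¹ s⁻¹)

Pre-initiator halves in 0.27 d at 0.568 d, while monomer in chains halves by the forward step in 10 d, about 39.2 times slower. The back reaction makes no difference to the peak. From the peak to 12 d, the fade rate gives 49.8% monomer in chains, and the flask holds 53.2%.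

**Second flask.** A neighbour charged with 2.4 M free monomer has a best of 94.4%; faded at the fade rate over the span I used above, that gives 50.7%. Its computed monomer in chains at the end is 52.7%.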